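**Plan**

- Retrosynthesis: the C6 ester and the two silyl ethers come off first; the 6β‑OH/7α‑OH pair goes back to the conjugated 6‑ketone 20; ring B of 20 is cut at C8–C9 to the 1‑allenylcyclobutanol 18; 18 is cut at C7–C6 (acetylide), C17 (formaldehyde), C9–C11 (enolate alkylation) and at C5–C6 plus C9–C10 (keteniminium [2+2]).
- Forward: ring A is bought as 2,2,6‑trimethylcyclohexanone; a four‑membered ring C5–C6–C9–C10 is fused onto its alkene, which also makes quaternary C10; the side chain is alkylated onto C9; ring B then arises by a two‑carbon ring expansion.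
- Enabling feature: the oxygen‑bearing C6 and the alkene carbon C9 are 1,4 to each other through the ring‑fusion carbons C5 and C10, so ring B can be stored as a strained cyclobutanol on ring A whose C6–C9 bond is traded for C8–C9 while C6 becomes the ketone.
- Stereochemistry: C10 from the auxiliary‑controlled cycloaddition; C5 by equilibration to the trans‑decalone; O7 (α) and O6 (β) by substrate control, both reagents avoiding the face under the axial methyls on C4 and C10; 13E from syn‑carboalumination.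

Key step: step 10

Remark: labdane numbering (C1–C20) is used for the decalin compounds and, in the discussion, for the carbons that become them.
Assumption: the C2‑symmetric auxiliary is used in the antipode that furnishes the (1R,6R) cycloadduct 9.

**Route**

Step 1
Reactants: 1 2,2,6‑trimethylcyclohexan‑1‑one
Product: 2 N'‑(2,2,6‑trimethylcyclohexylidene)‑4‑methylbenzenesulfonohydrazide
Conditions: TsNHNH2, cat. HCl, EtOH, reflux
Reagents that add atoms: 4‑methylbenzenesulfonohydrazide, Cc1ccc(cc1)S(=O)(=O)NN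
Why: Acid‑catalysed hydrazone condensation, which this hindered ketone is known to undergo with arenesulfonyl hydrazides.

Step 2
Reactants: 2 N'‑(2,2,6‑trimethylcyclohexylidene)‑4‑methylbenzenesulfonohydrazide
Product: 4 1,3,3‑trimethylcyclohex‑1‑ene, via (2,6,6‑trimethylcyclohex‑1‑en‑1‑yl)lithium 3 (not isolated)
Conditions: MeLi (2.2 equiv), Et2O, 0 °C → rt; H2O
Reagents that add atoms: none
Why: Shapiro reaction: the only α‑hydrogen is on the methyl‑bearing carbon, so loss of sulfinate and N2 gives one vinyllithium and, after protonation, one alkene.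

Step 3
Reactants: 5 trans‑2,5‑dimethylpyrrolidine
Product: 6 1‑(trans‑2,5‑dimethylpyrrolidin‑1‑yl)ethan‑1‑one
Conditions: Ac2O, Et3N, CH2Cl2, 0 °C → rt
Reagents that add atoms: acetic anhydride, CC(=O)OC(C)=O
Why: N‑acylation of a secondary amine; the stereocentres of the auxiliary are not touched.

Step 4
Reactants: 6 1‑(trans‑2,5‑dimethylpyrrolidin‑1‑yl)ethan‑1‑one (in the antipode that leads to 9); 4 1,3,3‑trimethylcyclohex‑1‑ene
Product: 9 (1R,6R)‑1,5,5‑trimethylbicyclo[4.2.0]octan‑7‑one, via keteniminium triflate 7 (not isolated), via cyclobutaniminium triflate 8 (not isolated)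
Conditions: Tf2O, 2,4,6‑collidine, 4 (3 equiv), ClCH2CH2Cl, 0 → 80 °C; then H2O, aq. NaHCO3
Reagents that add atoms: water, O
Why: Keteniminium–alkene [2+2] cycloaddition (Ghosez type) and iminium hydrolysis: the central carbon bonds to the less substituted alkene carbon (future C5) and the CH2 terminus to the methyl‑bearing carbon, which makes quaternary C10, while the auxiliary should select the alkene face and the suprafacial addition gives the cis ring fusion.

Step 5
Reactants: 10 4‑iodobut‑1‑yne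
Product: 12 (2E)‑5‑iodo‑3‑methylpent‑2‑en‑1‑ol, via alkenyldimethylalane 11 (not isolated)
Conditions: Me3Al, Cp2ZrCl2 (0.2 equiv), CH2Cl2, 0 °C → rt; (CH2O)n, THF; aq. HCl
Reagents that add atoms: trimethylaluminium, C[Al](C)C; formaldehyde (as paraformaldehyde), C=O
Why: Zirconium‑catalysed syn‑carboalumination (Negishi) of the terminal alkyne, then hydroxymethylation of the alkenylalane; syn addition with aluminium on the terminal carbon fixes the E trisubstituted alkene.

Step 6
Reactants: 12 (2E)‑5‑iodo‑3‑methylpent‑2‑en‑1‑ol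
Product: 13 tert‑butyl{[(2E)‑5‑iodo‑3‑methylpent‑2‑en‑1‑yl]oxy}dimethylsilane
Conditions: t‑BuMe2SiCl, imidazole, DMF, 0 °C
Reagents that add atoms: tert‑butylchlorodimethylsilane, CC(C)(C)[Si](C)(C)Cl
Why: Standard silylation of a primary alcohol.

Step 7
Reactants: 9 (1R,6R)‑1,5,5‑trimethylbicyclo[4.2.0]octan‑7‑one; 13 tert‑butyl{[(2E)‑5‑iodo‑3‑methylpent‑2‑en‑1‑yl]oxy}dimethylsilane
Product: 15 (1R,6R)‑8‑{(3E)‑5‑[(tert‑butyldimethylsilyl)oxy]‑3‑methylpent‑3‑en‑1‑yl}‑1,5,5‑trimethylbicyclo[4.2.0]octan‑7‑one (both C8 epimers), via lithium enolate 14 (not isolated)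
Conditions: LiN(i‑Pr)2, THF, −78 °C; 13, DMPU, −78 → −20 °C
Reagents that add atoms: none
Why: Kinetic enolate alkylation (SN2): the cyclobutanone enolises away from the ring fusion, so only the CH2 carbon (future C9) is alkylated, and its configuration is of no consequence because it becomes sp2.

Step 8
Reactants: 15 (1R,6R)‑8‑{(3E)‑5‑[(tert‑butyldimethylsilyl)oxy]‑3‑methylpent‑3‑en‑1‑yl}‑1,5,5‑trimethylbicyclo[4.2.0]octan‑7‑one
Product: 16 (1R,6R)‑8‑{(3E)‑5‑[(tert‑butyldimethylsilyl)oxy]‑3‑methylpent‑3‑en‑1‑yl}‑7‑ethynyl‑1,5,5‑trimethylbicyclo[4.2.0]octan‑7‑ol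
Conditions: HC≡CMgBr, THF, −20 → 0 °C; H2O
Reagents that add atoms: ethynylmagnesium bromide, C#C[Mg]Br
Why: 1,2‑Addition of an alkynyl Grignard reagent to a strained, electrophilic cyclobutanone; the carbinol configuration does not matter because this carbon becomes the C6 ketone.

Step 9
Reactants: 16 (1R,6R)‑8‑{(3E)‑5‑[(tert‑butyldimethylsilyl)oxy]‑3‑methylpent‑3‑en‑1‑yl}‑7‑ethynyl‑1,5,5‑trimethylbicyclo[4.2.0]octan‑7‑ol
Product: 18 (1R,6R)‑8‑{(3E)‑5‑[(tert‑butyldimethylsilyl)oxy]‑3‑methylpent‑3‑en‑1‑yl}‑1,5,5‑trimethyl‑7‑(propa‑1,2‑dien‑1‑yl)bicyclo[4.2.0]octan‑7‑ol, via propargylic amine 17 (not isolated)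
Conditions: CuI (copper iodide, 0.5 equiv), (CH2O)n, (c‑C6H11)2NH, 1,4‑dioxane, reflux
Reagents that add atoms: formaldehyde (as paraformaldehyde), C=O
Why: Crabbé homologation (copper‑mediated Mannich reaction, then hydride transfer and elimination from the propargylic amine) turns the terminal alkyne into the terminal allene; the added carbon becomes the C8 methyl (C17).

Step 10
Reactants: 18 (1R,6R)‑8‑{(3E)‑5‑[(tert‑butyldimethylsilyl)oxy]‑3‑methylpent‑3‑en‑1‑yl}‑1,5,5‑trimethyl‑7‑(propa‑1,2‑dien‑1‑yl)bicyclo[4.2.0]octan‑7‑ol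
Product: 20 (5S,9S,10R)‑15‑[(tert‑butyldimethylsilyl)oxy]labda‑7,13E‑dien‑6‑one, via cis‑fused enone 19 (not isolated)
Conditions: [Rh(OH)(cod)]2 (2.5 mol %), DTBM‑SEGPHOS (6 mol %), toluene, 80 °C; then NaOMe (0.3 equiv), MeOH, 50 °C
Reagents that add atoms: none
Why: Hydroxide/alkoxide exchange puts monovalent rhodium on O6; β‑carbon elimination then breaks the C6–C9 bond of the four‑membered ring (its strain, about 26 kcal/mol, and the new C6=O bond drive the step), and the resulting C9–rhodium bond adds across the C7=C8 bond of the allenyl ketone so that C9 bonds to the central allene carbon C8. The ring so closed is the six‑membered ring B and the closure is a 6‑endo carbometalation (C7 and C8 both end up in the ring); protonation of the rhodium dienolate at the terminal allene carbon by the next molecule of 18 makes the C8 methyl and returns the alkoxide. The closest known reaction type is the rhodium‑catalysed ring expansion of 1‑allenyl tert‑cyclobutanols to 3‑methylcyclohex‑2‑enones by β‑carbon elimination and intramolecular 1,4‑addition. No stereocentre of the target is made here: C10 is carried through, C9 is formed as a mixture and becomes sp2 in step 11, and C5, held cis by the four‑membered ring, is equilibrated by methoxide in the same flask (through the C5=C6 enolate) to the trans‑decalone with the side chain equatorial. The step needs scission of C6–C9 and not of the ring‑fusion bond C6–C5, and carbometalation before β‑hydride loss from C9–Rh: the first is secured because rhodium on C5 would be wedged between the quaternary carbons C4 and C10 while C9 has only one such neighbour, the second because the allenyl ketone stays chelated to the same metal centre, whose bisphosphine leaves no free site.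

Step 11
Reactants: 20 (5S,9S,10R)‑15‑[(tert‑butyldimethylsilyl)oxy]labda‑7,13E‑dien‑6‑one
Product: 22 (5S,7S,10S)‑15‑[(tert‑butyldimethylsilyl)oxy]‑7‑hydroxylabda‑8,13E‑dien‑6‑one, via potassium dienolate 21 (not isolated)
Conditions: KOt‑Bu (1.1 equiv), THF, 0 °C → rt; then 3‑phenyl‑2‑(phenylsulfonyl)oxaziridine, −78 °C; H2O
Reagents that add atoms: 3‑phenyl‑2‑(phenylsulfonyl)oxaziridine, O=S(=O)(c1ccccc1)N1OC1c1ccccc1
Why: Under equilibrating conditions KOt‑Bu is expected to give the extended dienolate with the endocyclic, fully substituted C8=C9 bond (the isophorone pattern), and electrophilic α‑hydroxylation with the Davis oxaziridine then places oxygen on C7 from the α‑face, anti to the axial C10 methyl, leaving the 8(9)‑alkene out of conjugation.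

Step 12
Reactants: 22 (5S,7S,10S)‑15‑[(tert‑butyldimethylsilyl)oxy]‑7‑hydroxylabda‑8,13E‑dien‑6‑one
Product: 23 (5S,6S,7S,10S)‑15‑[(tert‑butyldimethylsilyl)oxy]labda‑8,13E‑diene‑6,7‑diol
Conditions: Me4NBH(OAc)3, AcOH/MeCN, −30 °C
Reagents that add atoms: none
Why: Hydroxyl‑directed triacetoxyborohydride reduction: boron bound to the 7α‑oxygen delivers hydride to the α‑face of C6, which is also the only open face because the β‑face lies under the axial methyls on C4 and C10, so the 6β‑alcohol trans to O7 should result.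

Step 13
Reactants: 23 (5S,6S,7S,10S)‑15‑[(tert‑butyldimethylsilyl)oxy]labda‑8,13E‑diene‑6,7‑diol
Product: 24 (5S,6S,7S,10S)‑15‑[(tert‑butyldimethylsilyl)oxy]‑7‑[(triethylsilyl)oxy]labda‑8,13E‑dien‑6‑ol
Conditions: Et3SiCl, imidazole, CH2Cl2, −20 °C
Reagents that add atoms: chlorotriethylsilane, CC[Si](Cl)(CC)CC
Why: Standard silyl ether formation, expected to take only the allylic 7α‑hydroxyl because the 6β‑hydroxyl is 1,3‑diaxial to two methyl groups.

Step 14
Reactants: 24 (5S,6S,7S,10S)‑15‑[(tert‑butyldimethylsilyl)oxy]‑7‑[(triethylsilyl)oxy]labda‑8,13E‑dien‑6‑ol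
Product: 25 (5S,6S,7S,10S)‑15‑[(tert‑butyldimethylsilyl)oxy]‑7‑[(triethylsilyl)oxy]labda‑8,13E‑dien‑6‑yl 3‑methylbutanoate
Conditions: 3‑methylbutanoic anhydride, DMAP, Et3N, CH2Cl2, 40 °C
Reagents that add atoms: 3‑methylbutanoic anhydride, CC(C)CC(=O)OC(=O)CC(C)C
Why: DMAP‑catalysed acyl transfer (Steglich type) onto the one remaining hydroxyl; warming compensates for its axial, hindered position.

Step 15
Reactants: 25 (5S,6S,7S,10S)‑15‑[(tert‑butyldimethylsilyl)oxy]‑7‑[(triethylsilyl)oxy]labda‑8,13E‑dien‑6‑yl 3‑methylbutanoate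
Product: 26 (5S,6S,7S,10S)‑7,15‑dihydroxylabda‑8,13E‑dien‑6‑yl 3‑methylbutanoate
Conditions: HF·pyridine, THF, 0 °C → rt
Reagents that add atoms: none
Why: Fluoride‑mediated cleavage of both silyl ethers; the ester should stay on O6 because O6 and O7 are trans‑diaxial and cannot be bridged for acyl migration.

**Compound list**

1 | 2,2,6‑trimethylcyclohexan‑1‑one (racemic; its stereocentre is lost in step 2) | CC1CCCC(C)(C)C1=O | starting material
2 | N'‑(2,2,6‑trimethylcyclohexylidene)‑4‑methylbenzenesulfonohydrazide | CC1CCCC(C)(C)C1=NNS(=O)(=O)c1ccc(C)cc1 | intermediate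
3 | (2,6,6‑trimethylcyclohex‑1‑en‑1‑yl)lithium (formed in the flask) | [Li]C1=C(C)CCCC1(C)C | intermediate
4 | 1,3,3‑trimethylcyclohex‑1‑ene | CC1=CC(C)(C)CCC1 | intermediate
5 | trans‑2,5‑dimethylpyrrolidine (one enantiomer; auxiliary stereochemistry not shown in 5–8) | CC1CCC(C)N1 | starting material
6 | 1‑(trans‑2,5‑dimethylpyrrolidin‑1‑yl)ethan‑1‑one | CC1CCC(C)N1C(C)=O | intermediate
7 | trans‑1‑ethenylidene‑2,5‑dimethylpyrrolidin‑1‑ium trifluoromethanesulfonate (formed in the flask) | CC1CCC(C)[N+]1=C=C.[O-]S(=O)(=O)C(F)(F)F | intermediate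
8 | trans‑2,5‑dimethyl‑1‑[(1R,6R)‑1,5,5‑trimethylbicyclo[4.2.0]octan‑7‑ylidene]pyrrolidin‑1‑ium trifluoromethanesulfonate (formed in the flask) | CC1CCC(C)[N+]1=C1C[C@@]2(C)CCCC(C)(C)[C@@H]12.[O-]S(=O)(=O)C(F)(F)F | intermediate
9 | (1R,6R)‑1,5,5‑trimethylbicyclo[4.2.0]octan‑7‑one | O=C1C[C@@]2(C)CCCC(C)(C)[C@@H]12 | intermediate
10 | 4‑iodobut‑1‑yne | C#CCCI | starting material
11 | [(1E)‑4‑iodo‑2‑methylbut‑1‑en‑1‑yl]dimethylalumane (formed in the flask) | C[Al](C)/C=C(C)/CCI | intermediate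
12 | (2E)‑5‑iodo‑3‑methylpent‑2‑en‑1‑ol | OC/C=C(C)/CCI | intermediate
13 | tert‑butyl{[(2E)‑5‑iodo‑3‑methylpent‑2‑en‑1‑yl]oxy}dimethylsilane | CC(C)(C)[Si](C)(C)OC/C=C(C)/CCI | intermediate
14 | lithium (1R,6R)‑1,5,5‑trimethylbicyclo[4.2.0]oct‑7‑en‑7‑olate (formed in the flask) | [Li+].[O-]C1=C[C@@]2(C)CCCC(C)(C)[C@@H]12 | intermediate
15 | (1R,6R)‑8‑{(3E)‑5‑[(tert‑butyldimethylsilyl)oxy]‑3‑methylpent‑3‑en‑1‑yl}‑1,5,5‑trimethylbicyclo[4.2.0]octan‑7‑one (both C8 epimers) | O=C1C(CC/C(C)=C/CO[Si](C)(C)C(C)(C)C)[C@@]2(C)CCCC(C)(C)[C@@H]12 | intermediate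
16 | (1R,6R)‑8‑{(3E)‑5‑[(tert‑butyldimethylsilyl)oxy]‑3‑methylpent‑3‑en‑1‑yl}‑7‑ethynyl‑1,5,5‑trimethylbicyclo[4.2.0]octan‑7‑ol (diastereomers at C7 and C8) | C#CC1(O)C(CC/C(C)=C/CO[Si](C)(C)C(C)(C)C)[C@@]2(C)CCCC(C)(C)[C@@H]12 | intermediate
17 | (1R,6R)‑8‑{(3E)‑5‑[(tert‑butyldimethylsilyl)oxy]‑3‑methylpent‑3‑en‑1‑yl}‑7‑[3‑(dicyclohexylamino)prop‑1‑yn‑1‑yl]‑1,5,5‑trimethylbicyclo[4.2.0]octan‑7‑ol (formed in the flask) | C(C#CC1(O)C(CC/C(C)=C/CO[Si](C)(C)C(C)(C)C)[C@@]2(C)CCCC(C)(C)[C@@H]12)N(C1CCCCC1)C1CCCCC1 | intermediate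
18 | (1R,6R)‑8‑{(3E)‑5‑[(tert‑butyldimethylsilyl)oxy]‑3‑methylpent‑3‑en‑1‑yl}‑1,5,5‑trimethyl‑7‑(propa‑1,2‑dien‑1‑yl)bicyclo[4.2.0]octan‑7‑ol (diastereomers at C7 and C8) | C=C=CC1(O)C(CC/C(C)=C/CO[Si](C)(C)C(C)(C)C)[C@@]2(C)CCCC(C)(C)[C@@H]12 | intermediate
19 | (5R,10R)‑15‑[(tert‑butyldimethylsilyl)oxy]labda‑7,13E‑dien‑6‑one (cis‑fused, both C9 epimers; formed in the flask) | CC1=CC(=O)[C@@H]2C(C)(C)CCC[C@]2(C)C1CC/C(C)=C/CO[Si](C)(C)C(C)(C)C | intermediate
20 | (5S,9S,10R)‑15‑[(tert‑butyldimethylsilyl)oxy]labda‑7,13E‑dien‑6‑one (trans‑fused, 9α‑H) | CC1=CC(=O)[C@H]2C(C)(C)CCC[C@]2(C)[C@H]1CC/C(C)=C/CO[Si](C)(C)C(C)(C)C | intermediate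
21 | potassium (5S,10S)‑15‑[(tert‑butyldimethylsilyl)oxy]labda‑6,8,13E‑trien‑6‑olate (formed in the flask) | [K+].CC1=C(CC/C(C)=C/CO[Si](C)(C)C(C)(C)C)[C@@]2(C)CCCC(C)(C)[C@@H]2C([O-])=C1 | intermediate
22 | (5S,7S,10S)‑15‑[(tert‑butyldimethylsilyl)oxy]‑7‑hydroxylabda‑8,13E‑dien‑6‑one (7α‑OH) | CC1=C(CC/C(C)=C/CO[Si](C)(C)C(C)(C)C)[C@@]2(C)CCCC(C)(C)[C@@H]2C(=O)[C@H]1O | intermediate
23 | (5S,6S,7S,10S)‑15‑[(tert‑butyldimethylsilyl)oxy]labda‑8,13E‑diene‑6,7‑diol (6β,7α) | CC1=C(CC/C(C)=C/CO[Si](C)(C)C(C)(C)C)[C@@]2(C)CCCC(C)(C)[C@@H]2[C@H](O)[C@H]1O | intermediate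
24 | (5S,6S,7S,10S)‑15‑[(tert‑butyldimethylsilyl)oxy]‑7‑[(triethylsilyl)oxy]labda‑8,13E‑dien‑6‑ol | CC1=C(CC/C(C)=C/CO[Si](C)(C)C(C)(C)C)[C@@]2(C)CCCC(C)(C)[C@@H]2[C@H](O)[C@H]1O[Si](CC)(CC)CC | intermediate
25 | (5S,6S,7S,10S)‑15‑[(tert‑butyldimethylsilyl)oxy]‑7‑[(triethylsilyl)oxy]labda‑8,13E‑dien‑6‑yl 3‑methylbutanoate | CC1=C(CC/C(C)=C/CO[Si](C)(C)C(C)(C)C)[C@@]2(C)CCCC(C)(C)[C@@H]2[C@H](OC(=O)CC(C)C)[C@H]1O[Si](CC)(CC)CC | intermediate
26 | (5S,6S,7S,10S)‑7,15‑dihydroxylabda‑8,13E‑dien‑6‑yl 3‑methylbutanoate (CNP0173680.1) | CC1=C(CC/C(C)=C/CO)[C@@]2(C)CCCC(C)(C)[C@@H]2[C@H](OC(=O)CC(C)C)[C@H]1O | target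

**Step count and risks**

Total step count: 15. Longest linear sequence: 12 steps (1 to 26 through steps 1, 2, 4 and 7–15; steps 3 and 5–6 are side branches).

Step 4. What may go wrong: slow cycloaddition at the hindered trisubstituted alkene, and incomplete discrimination of the two alkene faces by the auxiliary. Fallback (robust racemic cycloaddition, then resolution): from 4, dichloroketene (Cl3CCOCl, Zn, Et2O) adds with the same regiochemistry to give racemic 8,8‑dichloro‑1,5,5‑trimethylbicyclo[4.2.0]octan‑7‑one F1. Zn in AcOH then removes both chlorines to give 9 together with its mirror image (1S,6S)‑1,5,5‑trimethylbicyclo[4.2.0]octan‑7‑one F2. The two are separated by preparative chromatography on a chiral stationary phase, and the route is rejoined at 9.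

Step 10. What may go wrong: β‑hydride elimination from the secondary C9–rhodium intermediate, or β‑carbon elimination toward the ring‑fusion carbon C5, before the carbometalation. Fallback (radical in place of organometallic ring expansion): from 15, (E)‑prop‑1‑enylmagnesium bromide gives the 7‑[(1E)‑prop‑1‑en‑1‑yl] carbinol F3. Its alkoxy radical, generated by photocatalytic proton‑coupled electron transfer ([Ir(dF(CF3)ppy)2(dtbbpy)]PF6, collidine, an arenethiol, blue light), undergoes β‑scission and 6‑endo radical addition to the enone so formed; this is the known two‑carbon ring expansion of 1‑alkenylcycloalkanols. The product is the saturated cis‑fused ketone (5R,10R)‑15‑[(tert‑butyldimethylsilyl)oxy]labd‑13E‑en‑6‑one F4. No β‑hydride pathway exists here, but the scission direction then rests on radical stability; in this manifold cleavage toward C5 (relief of crowding between C4 and C10) is at least as likely as cleavage toward C9, so this fallback removes only the β‑hydride problem. 2‑Iodoxybenzoic acid (DMSO, 70 °C) dehydrogenates F4 between C7 and C8 (C5 has no β‑hydrogen), and the methoxide equilibration of step 10 brings the material back to 20.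

Step 11. What may go wrong: enolisation toward the C8 methyl instead of C9, and epimerisation of the new carbinol carbon by alkoxide. Fallback (separate the equilibration from the oxidation): from 20, KOt‑Bu followed by cold aqueous acetic acid (kinetic α‑protonation) gives the deconjugated ketone (5S,10S)‑15‑[(tert‑butyldimethylsilyl)oxy]labda‑8,13E‑dien‑6‑one F5, which is purified as the single 8(9)‑ene. In F5 the C7 methylene between carbonyl and alkene is the only readily removed proton, so LiN(SiMe3)2 at −78 °C forms the same dienolate without a regiochemical choice. MoO5·pyridine·HMPA hydroxylates it, and the route is rejoined at 22. This only helps if the 8(9)‑ene is the favoured or separable isomer; it does not rescue a dienolate that prefers the methyl side.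

Further compounds
F1 | step 4 | 8,8‑dichloro‑1,5,5‑trimethylbicyclo[4.2.0]octan‑7‑one (racemic, cis‑fused; the (1S,6R) antipode is drawn) | O=C1C(Cl)(Cl)[C@@]2(C)CCCC(C)(C)[C@@H]12
F2 | step 4 | (1S,6S)‑1,5,5‑trimethylbicyclo[4.2.0]octan‑7‑one | O=C1C[C@]2(C)CCCC(C)(C)[C@H]12
F3 | step 10 | (1R,6R)‑8‑{(3E)‑5‑[(tert‑butyldimethylsilyl)oxy]‑3‑methylpent‑3‑en‑1‑yl}‑1,5,5‑trimethyl‑7‑[(1E)‑prop‑1‑en‑1‑yl]bicyclo[4.2.0]octan‑7‑ol | C/C=C/C1(O)C(CC/C(C)=C/CO[Si](C)(C)C(C)(C)C)[C@@]2(C)CCCC(C)(C)[C@@H]12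
F4 | step 10 | (5R,10R)‑15‑[(tert‑butyldimethylsilyl)oxy]labd‑13E‑en‑6‑one (cis‑fused; mixture at C8 and C9) | CC1CC(=O)[C@@H]2C(C)(C)CCC[C@]2(C)C1CC/C(C)=C/CO[Si](C)(C)C(C)(C)C
F5 | step 11 | (5S,10S)‑15‑[(tert‑butyldimethylsilyl)oxy]labda‑8,13E‑dien‑6‑one | CC1=C(CC/C(C)=C/CO[Si](C)(C)C(C)(C)C)[C@@]2(C)CCCC(C)(C)[C@@H]2C(=O)C1
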